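The plan rests on making ring D (the hydroxyphenyl ring) last, from open-chain carbon. Ring D is a 3-alkylphenol. Its bridge-bearing C1 and hydroxyl-bearing C3 are meta, the spacing that results when a ketone carbon and the keto carbon of an acetoacetate become linked through one CH. In a single operation the dianion of benzyl acetoacetate bonds through C4 to the ketone and, once acid is added, through C2 to the acetal carbon of a 3-oxo acetal. This gives two C–C bonds, the aromatic ring and its free OH. The precursor is the finished ring A–B–C diaryl ether bearing a CH2CH2COCH2CH(OMe)2 chain on ring C. One hydrogenolysis and loss of CO2 complete the target.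

Key step: step 7

Remark: rings are lettered A (3-methoxyphenyl), B (phenol ring bearing the aryloxy group), C (para-phenylene) and D (3-hydroxyphenyl); alkene 5 is carried as an E/Z mixture because both isomers give 6, carbinol 15 is racemic and its stereocentre is erased on aromatisation, and the target has no stereocentre.

Step 1
Reactants: 1 3-bromo-4-hydroxybenzaldehyde
Product: 2 4-(benzyloxy)-3-bromobenzaldehyde
Conditions: BnBr (1.1 equiv), K2CO3 (1.5 equiv), DMF, rt to 50 °C
Reagents that add atoms: benzyl bromide, BrCc1ccccc1
Why: Williamson ether synthesis, in which carbonate deprotonates the acidic phenol (para-formyl, ortho-bromo) and the phenoxide displaces bromide from the primary benzylic halide by SN2, leaving the aldehyde and the C–Br bond untouched.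

Step 2
Reactants: 2 4-(benzyloxy)-3-bromobenzaldehyde; 3 (3-methoxybenzyl)triphenylphosphonium chloride
Product: 5 bromostilbene 1-(benzyloxy)-2-bromo-4-[2-(3-methoxyphenyl)ethenyl]benzene (E/Z mixture), via benzylic ylide 4 (not isolated)
Conditions: 3 (1.2 equiv), KOt-Bu (1.25 equiv), THF, 0 °C; then 2, 0 °C to rt
Reagents that add atoms: none
Why: Wittig olefination, in which the semi-stabilised ylide 4 adds to the non-enolisable aromatic aldehyde and the oxaphosphetane collapses to alkene and phosphine oxide; the E/Z outcome is irrelevant because step 3 saturates the bond.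

Step 3
Reactants: 5 bromostilbene 1-(benzyloxy)-2-bromo-4-[2-(3-methoxyphenyl)ethenyl]benzene
Product: 6 bibenzyl bromide 1-(benzyloxy)-2-bromo-4-[2-(3-methoxyphenyl)ethyl]benzene
Conditions: TsNHNH2 (5 equiv, in portions), NaOAc buffer, DME/H2O, reflux
Reagents that add atoms: none
Why: Diimide reduction, in which HN=NH released from the sulfonyl hydrazide delivers two hydrogens to the non-polar C=C through a cyclic transition state and spares the C–Br bond and the benzyl ether, both of which catalytic hydrogenation would endanger.

Step 4
Reactants: 6 bibenzyl bromide 1-(benzyloxy)-2-bromo-4-[2-(3-methoxyphenyl)ethyl]benzene; 7 raspberry ketone 4-(4-hydroxyphenyl)butan-2-one (1.5 equiv)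
Product: 8 diaryl ether ketone 4-(4-{2-(benzyloxy)-5-[2-(3-methoxyphenyl)ethyl]phenoxy}phenyl)butan-2-one
Conditions: CuI (10 mol %), N,N-dimethylglycine hydrochloride (30 mol %), Cs2CO3 (2.5 equiv), 1,4-dioxane, 100 °C, argon
Reagents that add atoms: none
Why: Ligand-accelerated Ullmann diaryl ether synthesis, in which the amino-acid-bound phenoxide of monovalent copper inserts into the C–Br bond and reductively eliminates the ether; suspended carbonate in dioxane is a base that methyl ketones tolerate, and the cheap phenol is used in excess.

Step 5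
Reactants: 8 diaryl ether ketone 4-(4-{2-(benzyloxy)-5-[2-(3-methoxyphenyl)ethyl]phenoxy}phenyl)butan-2-one
Product: 10 terminal silyl enol ether {[4-(4-{2-(benzyloxy)-5-[2-(3-methoxyphenyl)ethyl]phenoxy}phenyl)but-1-en-2-yl]oxy}trimethylsilane, via lithium enolate 9 (not isolated)
Conditions: LiN(i-Pr)2 (1.15 equiv), THF, −78 °C, slow addition of 8; TMSCl (1.3 equiv), −78 to 0 °C; cold NaHCO3/pentane work-up, used crude
Reagents that add atoms: chlorotrimethylsilane, C[Si](C)(C)Cl
Why: Kinetic enolate formation and O-silylation, in which excess hindered amide at −78 °C removes a proton irreversibly from the unhindered methyl group rather than the CH2, and TMSCl traps enolate 9 on oxygen before it can equilibrate.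

Step 6
Reactants: 10 terminal silyl enol ether; 11 trimethyl orthoformate (1.5 equiv)
Product: 12 keto acetal 5-(4-{2-(benzyloxy)-5-[2-(3-methoxyphenyl)ethyl]phenoxy}phenyl)-1,1-dimethoxypentan-3-one
Conditions: TMSOTf (10 mol %), CH2Cl2, −78 °C; Et3N quench; chromatography on Et3N-washed silica
Reagents that add atoms: none
Why: Mukaiyama-type alkylation of a silyl enol ether by an orthoester, in which TMSOTf ionises 11 to the dimethoxycarbenium ion, the terminal enol carbon attacks it and silyl transfer to methoxide regenerates the catalyst, so the acetal carbon is placed only where step 5 put the double bond.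

Step 7
Reactants: 12 keto acetal 5-(4-{2-(benzyloxy)-5-[2-(3-methoxyphenyl)ethyl]phenoxy}phenyl)-1,1-dimethoxypentan-3-one; 13 benzyl acetoacetate (benzyl 3-oxobutanoate)
Product: 16 benzyl 4-[2-(4-{2-(benzyloxy)-5-[2-(3-methoxyphenyl)ethyl]phenoxy}phenyl)ethyl]-2-hydroxybenzoate, via acetoacetate dianion 14 (not isolated), via aldol adduct 15 (not isolated)
Conditions: 13 (1.5 equiv), NaH (1.6 equiv), THF, 0 °C; n-BuLi (1.55 equiv), 0 °C; 12, −78 °C; AcOH, −78 °C, aqueous wash; crude 15, TsOH·H2O (0.3 equiv), 5 Å MS, toluene, 50 °C
Reagents that add atoms: none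
Why: NaH and then n-BuLi turn 13 into dianion 14, whose more basic terminal carbon C4 adds to the ketone carbon of 12 at −78 °C in a dianion aldol addition while the acetal offers no electrophilic carbon under basic conditions, and a cold AcOH quench fixes adduct 15 before retro-aldol cleavage or lactonisation can begin. TsOH then ionises the acetal to an oxocarbenium ion that the enol carbon C2 of the β-keto ester captures in a 6-(enolendo)-exo-trig closure, after which loss of the second methanol and of the tertiary hydroxyl as water gives a cyclohexadienone that tautomerises to the phenol, aromatisation pulling every equilibrium forward. The closest known reaction type is the [3+3] cyclocondensation of acetoacetate 1,3-dianions, or of their bis-silyl dienol ethers, with 3-oxo acetals to salicylates. The only stereocentre formed, the carbinol carbon of 15, is racemic and vanishes on aromatisation, so no control element is needed. The step needs the pairing C4 to ketone and C2 to acetal, which the substrate secures because its two electrophilic carbons are switched on in turn, the ketone in base and the acetal only in acid, when C2 is the sole nucleophilic carbon left; a crossed pairing would merely place the ester between hydroxyl and chain and lead to the same phenol after step 9. The benzyl ester is chosen so that it falls together with the ring B benzyl ether in step 8.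

Step 8
Reactants: 16 benzyl 4-[2-(4-{2-(benzyloxy)-5-[2-(3-methoxyphenyl)ethyl]phenoxy}phenyl)ethyl]-2-hydroxybenzoate
Product: 17 salicylic acid 2-hydroxy-4-[2-(4-{2-hydroxy-5-[2-(3-methoxyphenyl)ethyl]phenoxy}phenyl)ethyl]benzoic acid
Conditions: H2 (1 atm), Pd/C (10 wt %), EtOAc/EtOH, rt
Reagents that add atoms: none
Why: Catalytic hydrogenolysis cleaves both benzylic C–O bonds (ester and aryl ether) in one operation, while the aryl methyl ether, the diaryl ether and the saturated bridges are inert under these conditions, and no benzyl ether is left to meet hot quinoline in step 9.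

Step 9
Reactants: 17 salicylic acid 2-hydroxy-4-[2-(4-{2-hydroxy-5-[2-(3-methoxyphenyl)ethyl]phenoxy}phenyl)ethyl]benzoic acid
Product: 18 target 2-{4-[2-(3-hydroxyphenyl)ethyl]phenoxy}-4-[2-(3-methoxyphenyl)ethyl]phenol
Conditions: quinoline (0.05 M), 200–210 °C, argon; EtOAc, 1 M HCl wash
Reagents that add atoms: none
Why: Thermal protodecarboxylation of a salicylic acid, in which the carboxyl-bearing carbon lies ortho to the hydroxyl and para to the alkyl chain and is therefore readily protonated to the keto tautomer (a β-keto acid), which expels CO2 in hot quinoline as salicylic acids and natural bibenzyl acids do; dilution and argon protect the free phenols.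

Compound list
1 | 3-bromo-4-hydroxybenzaldehyde | O=Cc1ccc(O)c(Br)c1 | starting material
2 | 4-(benzyloxy)-3-bromobenzaldehyde | O=Cc1ccc(OCc2ccccc2)c(Br)c1 | intermediate
3 | (3-methoxybenzyl)triphenylphosphonium chloride | COc1cccc(C[P+](c2ccccc2)(c2ccccc2)c2ccccc2)c1.[Cl-] | starting material
4 | (3-methoxybenzylidene)triphenylphosphorane (not isolated) | COc1cccc(C=P(c2ccccc2)(c2ccccc2)c2ccccc2)c1 | intermediate
5 | 1-(benzyloxy)-2-bromo-4-[2-(3-methoxyphenyl)ethenyl]benzene (E/Z mixture) | COc1cccc(C=Cc2ccc(OCc3ccccc3)c(Br)c2)c1 | intermediate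
6 | 1-(benzyloxy)-2-bromo-4-[2-(3-methoxyphenyl)ethyl]benzene | COc1cccc(CCc2ccc(OCc3ccccc3)c(Br)c2)c1 | intermediate
7 | raspberry ketone, 4-(4-hydroxyphenyl)butan-2-one | CC(=O)CCc1ccc(O)cc1 | starting material
8 | 4-(4-{2-(benzyloxy)-5-[2-(3-methoxyphenyl)ethyl]phenoxy}phenyl)butan-2-one | CC(=O)CCc1ccc(Oc2cc(CCc3cccc(OC)c3)ccc2OCc2ccccc2)cc1 | intermediate
9 | lithium 4-(4-{2-(benzyloxy)-5-[2-(3-methoxyphenyl)ethyl]phenoxy}phenyl)but-1-en-2-olate (not isolated) | [Li+].C=C([O-])CCc1ccc(Oc2cc(CCc3cccc(OC)c3)ccc2OCc2ccccc2)cc1 | intermediate
10 | {[4-(4-{2-(benzyloxy)-5-[2-(3-methoxyphenyl)ethyl]phenoxy}phenyl)but-1-en-2-yl]oxy}trimethylsilane | C=C(CCc1ccc(Oc2cc(CCc3cccc(OC)c3)ccc2OCc2ccccc2)cc1)O[Si](C)(C)C | intermediate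
11 | trimethyl orthoformate | COC(OC)OC | starting material
12 | 5-(4-{2-(benzyloxy)-5-[2-(3-methoxyphenyl)ethyl]phenoxy}phenyl)-1,1-dimethoxypentan-3-one | COC(OC)CC(=O)CCc1ccc(Oc2cc(CCc3cccc(OC)c3)ccc2OCc2ccccc2)cc1 | intermediate
13 | benzyl acetoacetate (benzyl 3-oxobutanoate) | CC(=O)CC(=O)OCc1ccccc1 | starting material
14 | sodium lithium 1,3-dianion of benzyl acetoacetate (not isolated) | [Na+].[Li+].[CH2-]C(=O)[CH-]C(=O)OCc1ccccc1 | intermediate
15 | benzyl 7-(4-{2-(benzyloxy)-5-[2-(3-methoxyphenyl)ethyl]phenoxy}phenyl)-5-(2,2-dimethoxyethyl)-5-hydroxy-3-oxoheptanoate (racemic, not isolated) | COC(OC)CC(O)(CCc1ccc(Oc2cc(CCc3cccc(OC)c3)ccc2OCc2ccccc2)cc1)CC(=O)CC(=O)OCc1ccccc1 | intermediate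
16 | benzyl 4-[2-(4-{2-(benzyloxy)-5-[2-(3-methoxyphenyl)ethyl]phenoxy}phenyl)ethyl]-2-hydroxybenzoate | O=C(OCc1ccccc1)c1ccc(CCc2ccc(Oc3cc(CCc4cccc(OC)c4)ccc3OCc3ccccc3)cc2)cc1O | intermediate
17 | 2-hydroxy-4-[2-(4-{2-hydroxy-5-[2-(3-methoxyphenyl)ethyl]phenoxy}phenyl)ethyl]benzoic acid | O=C(O)c1ccc(CCc2ccc(Oc3cc(CCc4cccc(OC)c4)ccc3O)cc2)cc1O | intermediate
18 | 2-{4-[2-(3-hydroxyphenyl)ethyl]phenoxy}-4-[2-(3-methoxyphenyl)ethyl]phenol (CNP0225725.0) | COc1cccc(CCc2ccc(O)c(Oc3ccc(CCc4cccc(O)c4)cc3)c2)c1 | target

Total step count: 9. Longest linear sequence: 9 steps (1, 2, 5, 6, 8, 10, 12, 16, 17, 18).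

Risk 1, step 7: The strongly basic dianion may take a proton from the CH2 group flanked by ketone and acetal, after which methoxide is expelled. The addition may also reverse, or the alkoxide may lactonise onto the ester before the quench. Either process would consume 12 without ring closure. The fallback sets out from 13, with 12 as partner, and replaces the anionic addition by a Lewis-acid [3+3] cyclocondensation of a neutral dinucleophile. TMSCl and Et3N in toluene at room temperature should convert 13 into benzyl 3-[(trimethylsilyl)oxy]but-2-enoate F1. Deprotonation of its methyl group with LiN(i-Pr)2 in THF at −78 °C and a second silylation should give 1-(benzyloxy)-1,3-bis[(trimethylsilyl)oxy]buta-1,3-diene F2. F2 and 12 with TiCl4 in CH2Cl2, −78 °C to room temperature, should join the terminal carbon to the activated ketone and the central carbon to the acetal. Aromatisation follows in the same flask, so no strong base ever meets the keto acetal. The fallback comes back to the route at 16.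

Risk 2, step 4: Copper may insert only slowly into the hindered, electron-rich C–Br bond next to the benzyloxy group. Hydrodebromination or base-induced self-condensation of the methyl ketone could then take over. The fallback sets out from 6 and forms the same C–O bond by an oxidative coupling at room temperature. n-BuLi is added to 6 and B(Oi-Pr)3 in THF at −78 °C, so that bromine–lithium exchange is followed by trapping in situ. Dilute HCl should then give {2-(benzyloxy)-5-[2-(3-methoxyphenyl)ethyl]phenyl}boronic acid F3. Chan–Lam coupling of F3 with 7 (Cu(OAc)2, pyridine, 4 Å MS, CH2Cl2, air, room temperature) needs neither heat nor carbonate base. The fallback comes back to the route at 8.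

Risk 3, step 9: Loss of CO2 may be slower than esterification between the carboxyl group and free phenols of other molecules. It may also be slower than oxidative degradation of the ring B phenol near 200 °C. The fallback sets out from 16, keeps ring B protected during the decarboxylation and uses a metal-mediated mechanism at lower temperature. LiOH in THF/MeOH/H2O at 50 °C should cleave only the ester and give 4-[2-(4-{2-(benzyloxy)-5-[2-(3-methoxyphenyl)ethyl]phenoxy}phenyl)ethyl]-2-hydroxybenzoic acid F4. Ag2CO3 (10 mol %) and AcOH (5 mol %) in DMSO at 120 °C should then replace the carboxyl group by hydrogen through an aryl–silver intermediate, the catalytic protodecarboxylation known for ortho-substituted benzoic acids. This gives 3-[2-(4-{2-(benzyloxy)-5-[2-(3-methoxyphenyl)ethyl]phenoxy}phenyl)ethyl]phenol F5. Hydrogenolysis of F5 (H2, Pd/C, EtOAc/EtOH, room temperature) then makes the last step a mild one. The fallback comes back to the route at 18.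

Further compounds
F1 | step 7 | benzyl 3-[(trimethylsilyl)oxy]but-2-enoate (E/Z mixture) | CC(O[Si](C)(C)C)=CC(=O)OCc1ccccc1
F2 | step 7 | 1-(benzyloxy)-1,3-bis[(trimethylsilyl)oxy]buta-1,3-diene (ketene acetal geometry undefined) | C=C(O[Si](C)(C)C)C=C(OCc1ccccc1)O[Si](C)(C)C
F3 | step 4 | {2-(benzyloxy)-5-[2-(3-methoxyphenyl)ethyl]phenyl}boronic acid | COc1cccc(CCc2ccc(OCc3ccccc3)c(B(O)O)c2)c1
F4 | step 9 | 4-[2-(4-{2-(benzyloxy)-5-[2-(3-methoxyphenyl)ethyl]phenoxy}phenyl)ethyl]-2-hydroxybenzoic acid | O=C(O)c1ccc(CCc2ccc(Oc3cc(CCc4cccc(OC)c4)ccc3OCc3ccccc3)cc2)cc1O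
F5 | step 9 | 3-[2-(4-{2-(benzyloxy)-5-[2-(3-methoxyphenyl)ethyl]phenoxy}phenyl)ethyl]phenol | Oc1cccc(CCc2ccc(Oc3cc(CCc4cccc(OC)c4)ccc3OCc3ccccc3)cc2)c1
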